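## Analysis of the target

Kushenol V (23) is a (2S)-flavanone: a chroman-4-one (rings A and C) that carries the aryl ring B at C2, its only stereocentre. C2 is a benzylic ether carbon β to the C4 ketone. Base can open ring C by retro-oxa-Michael reaction, and strong acid can ionise the C2–O1 bond with help from the 2′- and 4′-hydroxyls; both racemise C2, so it must be set under control and then kept away from base and hot acid. Ring A is a phloroglucinol unit with free hydroxyls at C5 and C7 and a prenyl group at C6 between them, so the C6 against C8 question has to be settled by construction. The trisubstituted alkene rules out hydrogenolysis and tolerates protic acid only under mild conditions (addition of HX, closure onto a neighbouring phenol). Ring B carries oxygen at C2′, C4′ and C5′, of which only C5′ is methylated, so the three oxygens must arrive differentiated. The difficulty is therefore the combination of a labile stereocentre, a regiodefined prenyl group and a selectively methylated, electron-rich ring B. The strategy rests on ring B: the C2′ hydroxyl and the C5′ methoxy are para to each other and C1′ is ortho to the hydroxyl. This is the pattern of the 4-methoxyphenol that forms when a Fischer carbene complex, a terminal alkyne and one carbonyl ligand combine, so ring B can be grown on a C2 alkyne after C2 has been fixed.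

## Retrosynthetic reasoning

23 is traced to 22, in which O5 and O7 carry methoxymethyl (MOM) groups and O4′ a tert-butyl group. Only protecting-group C–O bonds are cut. All three are acetal or tertiary ethers and should leave in one acidic solvolysis, while the C5′ methyl ether, which belongs to the target, stays.

22 is cut at C5′–C6′, C1′–C2′ and C2′–C3′, which dissolves ring B into the terminal alkyne 15 and the carbene complex 20. The alkyne supplies C1′ and C6′, the carbene carbon of 20 supplies C5′ with its methoxy, one carbonyl ligand of 20 supplies C2′ with the free hydroxyl, and the vinyl group of 20 supplies C4′ (with its oxygen) and C3′. Cutting here means that the three ring B oxygens arrive already told apart, that no hindered ortho-substituted aryl has to be joined to C2, and that C2 can be set earlier on a small molecule. The forward reaction must place C1′ next to the new hydroxyl, leave the ketone, the alkene and C2 alone, and release the arene from the chromium complex 21.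

20 is cut at the carbene carbon to tert-butyl vinyl ether 16 and Cr(CO)6 17. The vinyl ether is metalated at its α-carbon (18), the anion adds to a carbonyl ligand (19) and the acylate oxygen is methylated. This is the standard assembly of an alkoxycarbene complex and makes the convergent branch one flask long.

15 is traced to its C-silyl derivative 14, and 14 is cut at the C2–C(sp) bond to chromone 11 and trimethylsilylacetylene 12. The chromone is flat and achiral, and the bond is formed by conjugate alkynylation under copper catalysis with a chiral ligand, via the silyl enol ether 13. This is the only stereogenic step of the route and it belongs to a reaction type known for chromones. The silyl cap is there for handling and is removed under buffered conditions.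

11 is cut at O1–C2 and C3–C4. The ynone 10 closes by addition of its own phenol to the alkyne terminus, 10 comes from carbinol 9 by oxidation, and 9 from salicylaldehyde 8 by addition of a two-carbon acetylide. This route needs no acid, which the MOM ethers and the prenyl group would not all survive.

8 is cut at C4a–C4 to phenol 7 by ortho-formylation. This is where the C6 against C8 question is settled. In 7 the prenyl group is para to the hydroxyl and flanked by the two MOM ethers, so the two ortho positions are identical. Whichever is formylated, the free oxygen becomes O1 and the prenyl group ends at C6.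

7 is cut at its phenol C–O bond to arene 5, via boronate 6. The oxygen is introduced by sterically controlled C–H borylation and oxidation at the only unhindered C–H, so it is free from the start and distinct from the two protected oxygens. 5 is cut at the aryl–prenyl bond to 2 and prenyl bromide 3, via aryllithium 4 formed by metalation between the two MOM ethers, and 2 is the bis-MOM ether of resorcinol 1.

## Alternatives that were turned down

Alternative 1: Ring C is cut at C4a–C4, C4–C3 and O1–C2, leading to the ortho-iodophenol A2, the ring B arylacetylene A3 and a one-carbon carbonyl unit.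
- Forward key step: PdCl2(PPh3)2 (divalent palladium) with a secondary amine under a carbonylating atmosphere would give the alkynone by carbonylative coupling, and 6-endo closure would give flavone A1. The C2=C3 bond then has to be reduced enantioselectively.
- For it: it is the most convergent plan, its key step is a well-tried reaction type, and the ring B oxygen pattern is carried in by A3 rather than created in a metal-mediated step. On these points it is stronger than the chosen route.
- Against it: C2 is created last, by conjugate reduction of a hindered β-aryl chromone with an ortho-substituted aryl group. That reduction must distinguish the enone from the C4 ketone (over-reduction) and from the prenyl alkene (hydrogenation), and must tell apart the faces of a flat substrate. The closure can also go 5-exo to the aurone. A2 needs iodine placed next to an oxidisable alkene, and A3 needs its own multi-step synthesis with three oxygens differentiated by hand.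
- Comparison: the chosen route sets C2 early by a reaction type known for chromones and then builds ring B under neutral conditions that cannot touch C2.

Alternative 2: Ring C is cut at C2–C3, leading to the aryl diazomethyl ketone A5, in which ring B is already attached through an O1–CH2 benzyl ether.
- Forward key step: Rh2(PTTL)4 (divalent rhodium; the enantiomer that delivers 2S) would decompose A5, and the carbenoid carbon C3 would insert into the benzylic ether C–H bond to give the silyl-protected flavanone A4, forming ring C and C2 in one step.
- For it: ring and stereocentre are made together, ring B arrives complete, and the C–H bond is activated by the ether oxygen and the electron-rich arene. In directness of ring C formation it equals or beats the chosen route.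
- Against it: a carbenoid from a diazomethyl ketone has no donor group and is highly reactive and poorly discriminating, so asymmetric induction is uncertain. Attack on the ether oxygen gives an oxonium ylide and then a benzofuranone by benzyl shift. Six-membered insertion competes with cyclopropanation of the prenyl alkene and with addition to ring B. A5 must be made from a doubly ortho-substituted benzoic acid derivative, and four silyl ethers must finally be removed with fluoride, whose basicity endangers C2.
- Comparison: the chosen route keeps electrophilic carbenoid chemistry away from the alkene; a Fischer carbene does not attack an unactivated trisubstituted alkene under the conditions used. It concentrates its risk in one step whose regiochemistry follows a simple steric rule.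

Alternative 3: Ring C is cut at O1–C2 and C3–C4, leading to salicylaldehyde 8 of the present route and the ring B styrene A7.
- Forward key step: a chiral BINOL-derived phosphoric acid would ionise the acetal formed from 8 and an orthoformate to an α-methoxy ortho-quinone methide, which adds across A7 to give chroman A6 with C2 and C4 set.
- For it: it is convergent, catalytic and metal-free, it uses an intermediate that is made here anyway, and it joins ring B and sets C2 in one step. On convergence it is at least as good as the chosen route.
- Against it: the C4 centre is made only to be destroyed, and turning the C4 methyl ether into the ketone needs hydrolysis and oxidation at a doubly activated benzylic position next to very electron-rich rings. The acid that activates C4 can also ionise C2–O1. A7 is an electron-rich styrene that oligomerises under acid. The quinone methide from a 2,4,6-trioxygenated ring is strongly stabilised and therefore sluggish and unselective. The MOM ethers and the prenyl alkene are exposed to the acid catalyst.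
- Comparison: the chosen route reaches the C4 ketone with no redox correction and keeps acid for the last step only.

Key step: step 10

Assumption: the sense of induction of the CuI–StackPhos acetylide on chromone 11 is taken to be the same as on simpler chromones; the ligand enantiomer is chosen so that the acetylide adds to the Re face of C2 (O1 > C3 > H), which gives 2S.

## Route

Step 1
Reactants: 1 resorcinol (benzene-1,3-diol)
Product: 2 1,3-bis(methoxymethoxy)benzene
Conditions: MOMCl (2.5 equiv), i-Pr2NEt (3 equiv), CH2Cl2, 0 °C → rt
Reagents that add atoms: chloromethyl methyl ether (MOMCl), COCCl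
Why: O-Alkylation of both phenols by the α-chloro ether (Williamson-type acetal formation); the MOM ethers later direct lithiation, survive bases, Grignard reagents and neutral chromium chemistry, and leave under mild acid.

Step 2
Reactants: 2 1,3-bis(methoxymethoxy)benzene; 3 prenyl bromide (1-bromo-3-methylbut-2-ene)
Product: 5 1,3-bis(methoxymethoxy)-2-(3-methylbut-2-en-1-yl)benzene, via 2,6-bis(methoxymethoxy)phenyllithium 4 (not isolated)
Conditions: n-BuLi (1.1 equiv), THF, 0 °C → rt; CuI (10 mol%), then 3, −78 °C → rt
Reagents that add atoms: none
Why: Directed ortho-metalation: both MOM ethers chelate lithium, so deprotonation should occur only at C2 between them; copper-catalysed allylic substitution at the primary carbon of 3 then gives the linear prenyl group.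

Step 3
Reactants: 5 1,3-bis(methoxymethoxy)-2-(3-methylbut-2-en-1-yl)benzene
Product: 7 3,5-bis(methoxymethoxy)-4-(3-methylbut-2-en-1-yl)phenol, via arylboronic acid pinacol ester 6 (not isolated)
Conditions: [Ir(OMe)(cod)]2 (1.5 mol%), 4,4′-di-tert-butyl-2,2′-bipyridine (3 mol%), B2pin2 (0.6 equiv), THF, 60 °C; then 30% H2O2, aq. NaOH, 0 °C → rt
Reagents that add atoms: bis(pinacolato)diboron, CC1(C)OB(OC1(C)C)B1OC(C)(C)C(C)(C)O1 (boron of intermediate 6 only); hydrogen peroxide, OO
Why: Iridium-catalysed aromatic C–H borylation is sterically controlled and should take the only C–H without an ortho substituent, C5, para to the prenyl group; basic peroxide, which does not epoxidise an isolated alkene, then converts C–B into C–OH. The new oxygen is free from the start and so differs from the two MOM-protected oxygens.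

Step 4
Reactants: 7 3,5-bis(methoxymethoxy)-4-(3-methylbut-2-en-1-yl)phenol
Product: 8 2-hydroxy-4,6-bis(methoxymethoxy)-5-(3-methylbut-2-en-1-yl)benzaldehyde
Conditions: MgCl2 (2 equiv), Et3N (4 equiv), (CH2O)n (6 equiv), MeCN, reflux
Reagents that add atoms: paraformaldehyde (source of formaldehyde), C=O
Why: Magnesium phenoxide-directed ortho-formylation (Casnati–Skattebøl reaction): hydroxymethylation at the ortho carbon, then hydride transfer to a second formaldehyde. The two ortho positions of 7 are identical by symmetry and the para position is blocked, so only one aldehyde can form, and the prenyl group is thereby fixed at the later C6.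

Step 5
Reactants: 8 2-hydroxy-4,6-bis(methoxymethoxy)-5-(3-methylbut-2-en-1-yl)benzaldehyde
Product: 9 rac-1-[2-hydroxy-4,6-bis(methoxymethoxy)-5-(3-methylbut-2-en-1-yl)phenyl]prop-2-yn-1-ol
Conditions: HC≡CMgBr (3 equiv), THF, 0 °C → rt; aq. NH4Cl; used crude
Reagents that add atoms: ethynylmagnesium bromide, C#C[Mg]Br
Why: Grignard 1,2-addition to the aldehyde; the first equivalent is used up by the phenol and the excess compensates for the lower electrophilicity of this electron-rich magnesium phenoxide aldehyde. The carbinol centre is racemic and is removed in step 6.

Step 6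
Reactants: 9 rac-1-[2-hydroxy-4,6-bis(methoxymethoxy)-5-(3-methylbut-2-en-1-yl)phenyl]prop-2-yn-1-ol
Product: 11 5,7-bis(methoxymethoxy)-6-(3-methylbut-2-en-1-yl)-4H-chromen-4-one, via 1-(2-hydroxyaryl)prop-2-yn-1-one 10 (not isolated)
Conditions: MnO2 (10 equiv), CH2Cl2, rt; filter; K2CO3 (0.2 equiv), acetone, rt
Reagents that add atoms: none
Why: MnO2 oxidises the benzylic, propargylic alcohol selectively; the ortho-phenoxide then adds to the unsubstituted β-carbon of the ynone (6-endo-dig oxa-Michael addition) and closes ring C as the chromone.

Step 7
Reactants: 11 5,7-bis(methoxymethoxy)-6-(3-methylbut-2-en-1-yl)-4H-chromen-4-one; 12 trimethylsilylacetylene (ethynyltrimethylsilane)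
Product: 14 (2S)-5,7-bis(methoxymethoxy)-6-(3-methylbut-2-en-1-yl)-2-[(trimethylsilyl)ethynyl]chroman-4-one, via 4-silyloxy-2H-chromene 13 (not isolated)
Conditions: CuI (10 mol%), StackPhos (11 mol%, enantiomer that gives 2S), TBSOTf (1.3 equiv), i-Pr2NEt (1.6 equiv), 12 (1.5 equiv), toluene, −78 → −30 °C; then 1 M HCl, THF, 0 °C
Reagents that add atoms: tert-butyldimethylsilyl trifluoromethanesulfonate (TBSOTf), CC(C)(C)[Si](C)(C)OS(=O)(=O)C(F)(F)F (silyl group of intermediate 13 only)
Why: TBSOTf silylates the pyrone carbonyl to a 4-silyloxybenzopyrylium ion, and the copper acetylide from 12, CuI and the amine adds to C2 within the pocket of the axially chiral P,N ligand (enantioselective copper-catalysed alkynylation of chromones); the ligand enantiomer is the one that directs the acetylide to the Re face of C2, which gives 2S. Cold dilute acid then hydrolyses silyl enol ether 13 by protonation at C3, without an enolate that could open ring C.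

Step 8
Reactants: 14 (2S)-5,7-bis(methoxymethoxy)-6-(3-methylbut-2-en-1-yl)-2-[(trimethylsilyl)ethynyl]chroman-4-one
Product: 15 (2S)-2-ethynyl-5,7-bis(methoxymethoxy)-6-(3-methylbut-2-en-1-yl)chroman-4-one
Conditions: TBAF (1.1 equiv), AcOH (1.5 equiv), THF, 0 °C
Reagents that add atoms: none
Why: Protodesilylation of an alkynylsilane: fluoride attacks silicon and the acetic acid buffer protonates the acetylide at once. The near-neutral medium avoids enolisation at C3 and the retro-oxa-Michael opening that would racemise C2.

Step 9
Reactants: 16 tert-butyl vinyl ether (2-ethenyloxy-2-methylpropane); 17 hexacarbonylchromium Cr(CO)6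
Product: 20 pentacarbonyl[(1-tert-butoxyvinyl)(methoxy)carbene]chromium (CO)5Cr=C(OCH3)C(OC(CH3)3)=CH2, via 1-tert-butoxyvinyllithium 18 (not isolated), via lithium pentacarbonyl(2-tert-butoxyacryloyl)chromate 19 (not isolated)
Conditions: t-BuLi (1.0 equiv), THF, −78 → 0 °C; Cr(CO)6 (1.0 equiv), THF, 0 °C → rt; MeOTf (1.2 equiv), CH2Cl2, 0 °C
Reagents that add atoms: methyl trifluoromethanesulfonate (MeOTf), COS(=O)(=O)C(F)(F)F
Why: Fischer carbene synthesis: α-deprotonation of the alkyl vinyl ether by tert-butyllithium, addition of the vinyllithium to a carbonyl ligand of Cr(CO)6 and O-methylation of the acylchromate by a hard methylating agent. The α-alkoxy group makes the alkenyl complex α-branched, like the stable isopropenyl complexes, which should suppress the polymerisation of unsubstituted vinyl complexes.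

Step 10
Reactants: 15 (2S)-2-ethynyl-5,7-bis(methoxymethoxy)-6-(3-methylbut-2-en-1-yl)chroman-4-one; 20 pentacarbonyl[(1-tert-butoxyvinyl)(methoxy)carbene]chromium
Product: 22 (2S)-2-(4-tert-butoxy-2-hydroxy-5-methoxyphenyl)-5,7-bis(methoxymethoxy)-6-(3-methylbut-2-en-1-yl)chroman-4-one, via tricarbonylchromium arene complex 21 (not isolated)
Conditions: 20 (1.5 equiv), THF (0.05 M, degassed), 50 °C, argon; then air, CH2Cl2, daylight, rt
Reagents that add atoms: none
Why: Proposed new method: the closest known reaction type is the Dötz benzannulation of alkenyl(methoxy)carbene complexes of zerovalent chromium with terminal alkynes to 4-methoxyphenols, and the 1-alkoxyvinyl complex 20 has not been shown as the partner. Thermal loss of one carbonyl ligand from 20 should open a site for alkyne 15, which inserts into the chromium–carbene bond so that the carbene carbon (C5′) bonds to the terminal CH (C6′) and the new carbene carbon is C1′. Carbonyl insertion at C1′ gives a chromium-bound dienylketene (bond C1′–C2′), and six-electron electrocyclisation of the ketene carbon onto the vinyl CH2 (bond C2′–C3′) closes ring B as a cyclohexadienone that tautomerises to the phenol, held as complex 21 until air oxidises the metal away. The required regioselectivity, C1′ next to the new hydroxyl, should follow from the steric rule for terminal alkynes: the bulky chromanyl substituent ends beside the carbon that comes from the carbonyl ligand. The α-tert-butoxy group is a donor on the diene terminus and should not hinder the electrocyclisation, and phenol formation is the normal outcome for alkenyl complexes in THF. The ketone, the MOM ethers and the trisubstituted prenyl alkene are not partners for a Fischer carbene at 50 °C under neutral conditions. No acid or base is present, so C2, which is not touched, should keep its S configuration; no new stereocentre is formed.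

Step 11
Reactants: 22 (2S)-2-(4-tert-butoxy-2-hydroxy-5-methoxyphenyl)-5,7-bis(methoxymethoxy)-6-(3-methylbut-2-en-1-yl)chroman-4-one
Product: 23 Kushenol V [(2S)-2-(2,4-dihydroxy-5-methoxyphenyl)-5,7-dihydroxy-6-(3-methylbut-2-en-1-yl)chroman-4-one]
Conditions: HCl (3 M in MeOH), 40 °C
Reagents that add atoms: none
Why: Acid-catalysed acetal solvolysis of both MOM ethers, with methanol trapping the oxocarbenium ion, and SN1 cleavage of the aryl tert-butyl ether with loss of isobutene; the aryl methyl ether is stable. Methanol as solvent intercepts the cations, and the moderate temperature should limit reaction of the prenyl group and ionisation at C2.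

## Compound list

1 | resorcinol (benzene-1,3-diol) | Oc1cccc(O)c1 | starting material
2 | 1,3-bis(methoxymethoxy)benzene | COCOc1cccc(OCOC)c1 | intermediate
3 | prenyl bromide (1-bromo-3-methylbut-2-ene) | CC(C)=CCBr | starting material
4 | 2,6-bis(methoxymethoxy)phenyllithium | [Li]c1c(OCOC)cccc1OCOC | intermediate (not isolated)
5 | 1,3-bis(methoxymethoxy)-2-(3-methylbut-2-en-1-yl)benzene | COCOc1cccc(OCOC)c1CC=C(C)C | intermediate
6 | 2-[3,5-bis(methoxymethoxy)-4-(3-methylbut-2-en-1-yl)phenyl]-4,4,5,5-tetramethyl-1,3,2-dioxaborolane | COCOc1cc(B2OC(C)(C)C(C)(C)O2)cc(OCOC)c1CC=C(C)C | intermediate (not isolated)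
7 | 3,5-bis(methoxymethoxy)-4-(3-methylbut-2-en-1-yl)phenol | COCOc1cc(O)cc(OCOC)c1CC=C(C)C | intermediate
8 | 2-hydroxy-4,6-bis(methoxymethoxy)-5-(3-methylbut-2-en-1-yl)benzaldehyde | O=Cc1c(O)cc(OCOC)c(CC=C(C)C)c1OCOC | intermediate
9 | rac-1-[2-hydroxy-4,6-bis(methoxymethoxy)-5-(3-methylbut-2-en-1-yl)phenyl]prop-2-yn-1-ol | C#CC(O)c1c(O)cc(OCOC)c(CC=C(C)C)c1OCOC | intermediate
10 | 1-[2-hydroxy-4,6-bis(methoxymethoxy)-5-(3-methylbut-2-en-1-yl)phenyl]prop-2-yn-1-one | C#CC(=O)c1c(O)cc(OCOC)c(CC=C(C)C)c1OCOC | intermediate (not isolated)
11 | 5,7-bis(methoxymethoxy)-6-(3-methylbut-2-en-1-yl)-4H-chromen-4-one | O=c1ccoc2cc(OCOC)c(CC=C(C)C)c(OCOC)c12 | intermediate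
12 | trimethylsilylacetylene (ethynyltrimethylsilane) | C#C[Si](C)(C)C | starting material
13 | (2S)-4-(tert-butyldimethylsilyloxy)-5,7-bis(methoxymethoxy)-6-(3-methylbut-2-en-1-yl)-2-[(trimethylsilyl)ethynyl]-2H-chromene | C[Si](C)(C)C#C[C@@H]1C=C(O[Si](C)(C)C(C)(C)C)c2c(cc(OCOC)c(CC=C(C)C)c2OCOC)O1 | intermediate (not isolated)
14 | (2S)-5,7-bis(methoxymethoxy)-6-(3-methylbut-2-en-1-yl)-2-[(trimethylsilyl)ethynyl]chroman-4-one | C[Si](C)(C)C#C[C@@H]1CC(=O)c2c(cc(OCOC)c(CC=C(C)C)c2OCOC)O1 | intermediate
15 | (2S)-2-ethynyl-5,7-bis(methoxymethoxy)-6-(3-methylbut-2-en-1-yl)chroman-4-one | C#C[C@@H]1CC(=O)c2c(cc(OCOC)c(CC=C(C)C)c2OCOC)O1 | intermediate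
16 | tert-butyl vinyl ether | C=COC(C)(C)C | starting material
17 | hexacarbonylchromium, Cr(CO)6 | O=C=[Cr](=C=O)(=C=O)(=C=O)(=C=O)=C=O | starting material
18 | 1-tert-butoxyvinyllithium | [Li]C(=C)OC(C)(C)C | intermediate (not isolated)
19 | lithium pentacarbonyl(2-tert-butoxyacryloyl)chromate | [Li+].[O-]C(C(=C)OC(C)(C)C)=[Cr](=C=O)(=C=O)(=C=O)(=C=O)=C=O | intermediate (not isolated)
20 | pentacarbonyl[(1-tert-butoxyvinyl)(methoxy)carbene]chromium | COC(C(=C)OC(C)(C)C)=[Cr](=C=O)(=C=O)(=C=O)(=C=O)=C=O | intermediate
21 | tricarbonylchromium complex of 22, metal η6-bound to ring B (written as arene and Cr(CO)3 fragment) | COc1cc([C@@H]2CC(=O)c3c(cc(OCOC)c(CC=C(C)C)c3OCOC)O2)c(O)cc1OC(C)(C)C.O=C=[Cr](=C=O)=C=O | intermediate (not isolated)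
22 | (2S)-2-(4-tert-butoxy-2-hydroxy-5-methoxyphenyl)-5,7-bis(methoxymethoxy)-6-(3-methylbut-2-en-1-yl)chroman-4-one | COc1cc([C@@H]2CC(=O)c3c(cc(OCOC)c(CC=C(C)C)c3OCOC)O2)c(O)cc1OC(C)(C)C | intermediate
23 | Kushenol V, (2S)-2-(2,4-dihydroxy-5-methoxyphenyl)-5,7-dihydroxy-6-(3-methylbut-2-en-1-yl)chroman-4-one | COc1cc([C@@H]2CC(=O)c3c(cc(O)c(CC=C(C)C)c3O)O2)c(O)cc1O | target

## Step count and least certain steps

Total step count: 11. Longest linear sequence: 10 steps (steps 1 to 8, 10 and 11, from 1); the carbene branch (step 9) is one step from 16 and 17.

**Step 10 (key step, proposed new method).**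
- Most likely failure: the carbene fails to enter the benzannulation manifold. After loss of a carbonyl ligand the tert-butoxy oxygen may chelate chromium and block uptake of the alkyne. The electron-rich vinylketene may also be diverted (cyclobutenone formation, or incorporation of a second alkyne), or the enol ether may be lost through adventitious acid.
- Fallback with known chemistry: it sets out from chromone 11 and comes back at 23, bringing ring B in as a finished aryl group by asymmetric conjugate addition of an arylboronic acid to a chromone. Purchasable 4-methoxybenzene-1,3-diol F1 would be protected (MOMCl, i-Pr2NEt) as 1-methoxy-2,4-bis(methoxymethoxy)benzene F2. Bromination with N-bromosuccinimide in MeCN should go para to the C2 MOM ether and ortho to the C4 MOM ether, giving 1-bromo-5-methoxy-2,4-bis(methoxymethoxy)benzene F3. Bromine–lithium exchange (n-BuLi, −78 °C), B(O-i-Pr)3 and aqueous work-up would give [5-methoxy-2,4-bis(methoxymethoxy)phenyl]boronic acid F4. F4 would be added to 11 with Pd(OCOCF3)2 and a chiral pyridine–oxazoline ligand of the configuration that gives 2S, to give (2S)-2-[5-methoxy-2,4-bis(methoxymethoxy)phenyl]-5,7-bis(methoxymethoxy)-6-(3-methylbut-2-en-1-yl)chroman-4-one F5. HCl in MeOH as in step 11 would then give 23. The weak point is protodeboronation of the ortho-alkoxy boronic acid, which is why this is the fallback and not the plan.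

**Step 7.**
- Most likely failure: poor facial selectivity, because the C5 MOM ether sits peri to the silyloxy group and changes the shape of the pyrylium ion relative to the chromones for which the catalyst is known; partial cleavage of a MOM ether by the silyl triflate is a second risk.
- Fallback: it sets out from 11 and comes back at 14, replacing catalyst control by resolution. The same alkynylation run with CuI and no chiral ligand would give rac-5,7-bis(methoxymethoxy)-6-(3-methylbut-2-en-1-yl)-2-[(trimethylsilyl)ethynyl]chroman-4-one F6, and preparative HPLC on a chiral stationary phase would give 14.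

**Step 3.**
- Most likely failure: the iridium boryl and hydride species react with the prenyl alkene (hydroboration or double-bond migration) in competition with aromatic borylation.
- Fallback: it sets out from 2 and comes back at 7, installing the oxygen before the alkene is present. Borylation of 2 under the same catalyst at its mutually meta position would give 2-[3,5-bis(methoxymethoxy)phenyl]-4,4,5,5-tetramethyl-1,3,2-dioxaborolane F7, and oxidation would give 3,5-bis(methoxymethoxy)phenol F8. Silylation (i-Pr3SiCl, imidazole) would give [3,5-bis(methoxymethoxy)phenoxy]triisopropylsilane F9. Lithiation between the two MOM ethers and copper-catalysed reaction with 3 would give [3,5-bis(methoxymethoxy)-4-(3-methylbut-2-en-1-yl)phenoxy]triisopropylsilane F10, and TBAF would release 7.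

**Step 11.**
- Most likely failure: acid-induced reaction of the prenyl group (closure onto the C5 or C7 hydroxyl, or addition of HCl or methanol), alkylation of the electron-rich rings by the tert-butyl cation, or erosion of the configuration at C2 by reversible ionisation of C2–O1.
- Fallback: it sets out from 22 and comes back at 23, replacing protic solvolysis by silyl transfer. Me3SiOTf with 2,2′-bipyridyl in CH2Cl2 at 0 °C converts aryl MOM ethers into trimethylsilyl ethers, cleaves the tert-butyl ether and silylates the free phenol, giving (2S)-2-[5-methoxy-2,4-bis(trimethylsilyloxy)phenyl]-6-(3-methylbut-2-en-1-yl)-5,7-bis(trimethylsilyloxy)chroman-4-one F11, which water hydrolyses to 23 under nearly neutral conditions.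

## Further compounds

F1 | step 10 | 4-methoxybenzene-1,3-diol | COc1ccc(O)cc1O
F2 | step 10 | 1-methoxy-2,4-bis(methoxymethoxy)benzene | COCOc1ccc(OC)c(OCOC)c1
F3 | step 10 | 1-bromo-5-methoxy-2,4-bis(methoxymethoxy)benzene | COc1cc(Br)c(OCOC)cc1OCOC
F4 | step 10 | [5-methoxy-2,4-bis(methoxymethoxy)phenyl]boronic acid | COc1cc(B(O)O)c(OCOC)cc1OCOC
F5 | step 10 | (2S)-2-[5-methoxy-2,4-bis(methoxymethoxy)phenyl]-5,7-bis(methoxymethoxy)-6-(3-methylbut-2-en-1-yl)chroman-4-one | COc1cc([C@@H]2CC(=O)c3c(cc(OCOC)c(CC=C(C)C)c3OCOC)O2)c(OCOC)cc1OCOC
F6 | step 7 | rac-5,7-bis(methoxymethoxy)-6-(3-methylbut-2-en-1-yl)-2-[(trimethylsilyl)ethynyl]chroman-4-one | C[Si](C)(C)C#CC1CC(=O)c2c(cc(OCOC)c(CC=C(C)C)c2OCOC)O1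
F7 | step 3 | 2-[3,5-bis(methoxymethoxy)phenyl]-4,4,5,5-tetramethyl-1,3,2-dioxaborolane | COCOc1cc(OCOC)cc(B2OC(C)(C)C(C)(C)O2)c1
F8 | step 3 | 3,5-bis(methoxymethoxy)phenol | COCOc1cc(O)cc(OCOC)c1
F9 | step 3 | [3,5-bis(methoxymethoxy)phenoxy]triisopropylsilane | COCOc1cc(OCOC)cc(O[Si](C(C)C)(C(C)C)C(C)C)c1
F10 | step 3 | [3,5-bis(methoxymethoxy)-4-(3-methylbut-2-en-1-yl)phenoxy]triisopropylsilane | COCOc1cc(O[Si](C(C)C)(C(C)C)C(C)C)cc(OCOC)c1CC=C(C)C
F11 | step 11 | (2S)-2-[5-methoxy-2,4-bis(trimethylsilyloxy)phenyl]-6-(3-methylbut-2-en-1-yl)-5,7-bis(trimethylsilyloxy)chroman-4-one | COc1cc([C@@H]2CC(=O)c3c(cc(O[Si](C)(C)C)c(CC=C(C)C)c3O[Si](C)(C)C)O2)c(O[Si](C)(C)C)cc1O[Si](C)(C)C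
A1 | alternative 1 | 2-[5-methoxy-2,4-bis(methoxymethoxy)phenyl]-5,7-bis(methoxymethoxy)-6-(3-methylbut-2-en-1-yl)-4H-chromen-4-one | COc1cc(-c2cc(=O)c3c(cc(OCOC)c(CC=C(C)C)c3OCOC)o2)c(OCOC)cc1OCOC
A2 | alternative 1 | 2-iodo-3,5-bis(methoxymethoxy)-4-(3-methylbut-2-en-1-yl)phenol | COCOc1cc(O)c(I)c(OCOC)c1CC=C(C)C
A3 | alternative 1 | 1-ethynyl-5-methoxy-2,4-bis(methoxymethoxy)benzene | COc1cc(C#C)c(OCOC)cc1OCOC
A4 | alternative 2 | (2S)-2-[2,4-bis(tert-butyldimethylsilyloxy)-5-methoxyphenyl]-5,7-bis(tert-butyldimethylsilyloxy)-6-(3-methylbut-2-en-1-yl)chroman-4-one | COc1cc([C@@H]2CC(=O)c3c(cc(O[Si](C)(C)C(C)(C)C)c(CC=C(C)C)c3O[Si](C)(C)C(C)(C)C)O2)c(O[Si](C)(C)C(C)(C)C)cc1O[Si](C)(C)C(C)(C)C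
A5 | alternative 2 | 1-[2-{[2,4-bis(tert-butyldimethylsilyloxy)-5-methoxyphenyl]methoxy}-4,6-bis(tert-butyldimethylsilyloxy)-5-(3-methylbut-2-en-1-yl)phenyl]-2-diazoethan-1-one | [N-]=[N+]=CC(=O)c1c(OCc2cc(OC)c(O[Si](C)(C)C(C)(C)C)cc2O[Si](C)(C)C(C)(C)C)cc(O[Si](C)(C)C(C)(C)C)c(CC=C(C)C)c1O[Si](C)(C)C(C)(C)C
A6 | alternative 3 | (2S,4S)-2-[2-hydroxy-5-methoxy-4-(methoxymethoxy)phenyl]-4-methoxy-5,7-bis(methoxymethoxy)-6-(3-methylbut-2-en-1-yl)chroman | CO[C@H]1C[C@@H](c2cc(OC)c(OCOC)cc2O)Oc2cc(OCOC)c(CC=C(C)C)c(OCOC)c21
A7 | alternative 3 | 2-ethenyl-4-methoxy-5-(methoxymethoxy)phenol | C=Cc1cc(OC)c(OCOC)cc1O
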